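## Structural features

The target is a (2S)-flavanone: benzene ring A is fused along C4a–C8a to the dihydropyranone ring C, and the catechol ring B is attached at C2. Ring A is pentasubstituted in a phloroglucinol pattern with three different oxygens (ring oxygen O1 on C8a, free hydroxyl on C5, methyl ether on C7), the ketone carbon C4 on C4a and, on C8 between O1 and the methyl ether, a (Z)-4-hydroxy-3-methylbut-2-enyl chain; only C6 bears hydrogen. C2 is the only stereocentre and has no stereogenic neighbour, but it is benzylic, bonded to O1 and β to the C4 carbonyl, so base can erase it by retro-oxa-Michael opening of ring C and strong acid by ionisation of the C2–O1 bond, which the para oxygen of ring B assists. Other fragile sites are the trisubstituted Z-alkene with its primary allylic alcohol (ionisation, E/Z drift), the oxidisable catechol and the C8 methylene, which is both benzylic and allylic. The real difficulty is therefore not making C2 but closing ring C onto a fully differentiated ring A without exposing the finished flavanone to base, while the Z-alkene is carried through unchanged. The key step exploits that the two bonds joining ring C to ring A, O1–C8a and C4–C4a, end on neighbouring arene carbons, which are the two carbons of an aryne; the oxygen on C5 polarises that aryne so that an oxygen nucleophile goes to C8a and the carbanion appears on C4a. C2 can then be prepared beforehand as an open-chain benzylic carbinol, where catalytic ketone reduction is reliable.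

## Logic of the disconnections

31 to 30. The three aryl O–CH2 acetal bonds and the side-chain O–Si bond are cut. All four hydroxyls must be masked in the anionic key step, because a free O–H would protonate the aryl anion or add to the aryne. The skeleton is not simplified, but the masks are chosen to fall together. The forward step must use acid mild enough to leave C2 and the allylic alcohol alone, so the side-chain oxygen carries a triisopropylsilyl ether; an alkyl acetal there would be the slowest group to cleave and would set the acid strength for the whole step.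

30 to 21 and 25. O1–C8a and C4–C4a are cut. They sit on adjacent arene carbons, so one aryne can accept both partners, and the cut divides the molecule into two fragments of similar size: every ring A substituent on 21, the stereocentre on 25. Both fragments map onto 31 atom for atom:
- In 21 the triflate is on the future C8a (next to the side chain) and silicon on the future C4a (next to the acetal oxygen).
- The priority order O > aryl > CH2 > H is the same in 25 and 30, so retention keeps the descriptor S.

The forward step demands oxygen attack at C8a, acylation faster than protonation, and no free base near the product. Three design points serve this: the hydroxyl of 25 is deprotonated before the aryne is released, a crown-ether-solubilised fluoride lets the aryne form at or below 0 °C, and the side-chain silyl ether is bulky enough to ignore fluoride at that temperature.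

25 to 24, 23 and 22. The carbinol C–H bond is cut (back to the ketone of 24), then the bond between the ketone carbon and the α-CH2 (back to ester 23), then two O–CH2 acetal bonds (back to 22). The stereocentre becomes a prochiral aryl ketone, the best substrate class for catalytic transfer hydrogenation, and the carbon chain comes from a one-step acylation. The forward reduction must be face-selective under conditions that spare the aryl acetals.

21 to 19. The O–S bond of the triflate and the O–C(O) bond of the carbamate are cut. The carbamate is kept to this point because it directs both ring C–H functionalisations and can be removed by base alone, so the acid-sensitive arylsilane never meets acid. The forward step must triflate a phenoxide flanked by two ortho substituents.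

19 to 14 and 7. The bond between ring carbon C6 of 19 (the future C8) and the side-chain CH2 is cut. This is convergent and brings in the whole side chain with its alkene geometry already fixed. The forward step demands metalation at the one remaining position next to the carbamate, a nitrogen mask that lasts through the organocopper stage, substitution at the primary carbon of the allylic bromide, and retention of the Z geometry.

14 to 10, 9 and 8. The C–Si bond, the carbamate O–C(O) bond and one O–CH2 acetal bond are cut, back to a symmetrical diol. Each step is a single functionalisation of a simple arene. The forward sequence demands mono-protection of two equivalent hydroxyls, and lithiation between the carbamate and the acetal oxygen and not beside the methyl ether.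

7 to 6, 4, 3 and 1. The C–Br bond, the bond between the alkenyl carbon and the CH2OH carbon, the O–Si bond, and finally the C–I and C–CH3 bonds across the former alkyne are cut. The Z geometry then comes from one hydroxyl-directed anti-carbometalation of a three-carbon alkynol, and every later operation on the chain is stereoretentive. The forward steps demand clean anti addition and retention in the iodination, the lithium exchange and the substitution.

## Other disconnections considered

Alternative 1: The cut is the C2''=C3'' double bond of the side chain, with the future C4'' oxygen tied to O7 as an ester. In the forward sense the 8-allyl 7-methacrylate A1 would undergo ring-closing metathesis with the second-generation Grubbs catalyst to the seven-membered unsaturated lactone A2.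
- In favour: the ring can only hold a cis alkene, so the Z geometry is guaranteed. On this point the alternative is better than the chosen plan, which carries the geometry through four stereoretentive operations. Metathesis is also well-precedented and neutral, whereas step 13 is not precedented.
- Against: the step solves neither ring C nor C2, since A1 must already be an enantiopure flavanone with an 8-allyl group. The metathesis has to form a trisubstituted, ester-conjugated alkene in a medium ring. Afterwards the aryl lactone must be reduced to the allylic alcohol beside the C4 ketone, O7 must be methylated under base on a racemisable flavanone, and the diphenylmethylene ketal must be removed without hydrogenating the alkene.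
- Comparison: on structure it handles the alkene better and the core worse. On mechanism it is milder. On step economy it needs at least three operations after its key step where the chosen plan needs one, and a separate asymmetric entry to the core.

Alternative 2: The cuts are C4a–C8a, C5–C6 and C7–C8, so ring A is assembled from three alkynes. In the forward sense the tethered diyne A3 and methoxyacetylene A4 would combine under [Rh(cod)2]BF4 with a bisphosphine to give flavanone A5, closing rings C and A together.
- In favour: three C–C bonds and two rings in one catalytic step, which is better bond economy than the chosen plan. The tether fixes which carbon bears O1 and which bears C4, so there is no aryne regiochemistry to rely on (also better). C2 again comes from a preformed carbinol, which is equal.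
- Against: nothing in A4 dictates whether its methoxy carbon ends at C7 or C6. A3 contains an alkynyl ether of a secondary benzylic alcohol, prone to thermal elimination, and a β-alkoxy ynone that can lose its alkoxide by E1cB. A4 is volatile and polymerises readily. The tert-butyl ether needs stronger acid at the end than aryl acetals do.
- Comparison: on structure it avoids a prefunctionalised arene. On mechanism it depends on catalyst-controlled alkyne orientation, where the chosen plan uses the innate polarisation of an alkoxy aryne. On step economy the saving in the key step is likely spent on preparing A3.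

Alternative 3: The cut is C2–C3. In the forward sense the carbene generated from diazoketone A6 with a chiral dirhodium tetracarboxylate Rh2(O2CR)4 would insert into one enantiotopic benzylic C–H bond of the aryl benzyl ether to give the tetrakis-silyl flavanone A7.
- In favour: ring C and the C2 stereocentre are created together by a catalyst from an achiral precursor, so no chiral fragment has to be carried (better). Carbene insertion next to an ether oxygen is a known reaction class, whereas step 13 is new (better). The benzyl ether is trivial to install.
- Against: an acceptor-only keto carbene can also attack O1 to form a five-membered oxonium ylide and undergo a 1,2-shift, or add to the arene. Discrimination of the two benzylic hydrogens is usually modest for such carbenes. The diazoketone has to be built on an acyl carbon flanked by two ortho oxygens. Ring A with its side chain must still be made as in the chosen plan.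
- Comparison: the chosen plan sets C2 by a reliable ketone reduction and only has to keep it, whereas here the enantiomeric purity rests on the riskiest step. Step economy is about equal.

Key step: step 13

Assumption: the sense of induction in step 12 is taken to follow that of simple aryl alkyl ketones ((S,S)-ligand giving the (S)-carbinol); if it were opposite, the (R,R)-ligand would be used and nothing else changes.

## Route

Step 1
Reactants: 1 propargyl alcohol
Product: 3 (Z)-3-iodo-2-methylprop-2-en-1-ol, via vinylmagnesium alkoxide 2 (not isolated)
Conditions: MeMgBr (3 equiv), CuI (10 mol%), THF, −10 °C → rt; I2, −78 → 0 °C; H2O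
Reagents that add atoms: methylmagnesium bromide, C[Mg]Br; iodine, II
Why: Anti-carbomagnesiation of the magnesium alkoxide of a propargylic alcohol, catalysed by monovalent copper, puts methyl on C2 and magnesium on C3 cis to the CH2O group in chelate 2; iodinolysis of the C–Mg bond with retention fixes the Z geometry that the side chain keeps to the end.

Step 2
Reactants: 3 (Z)-3-iodo-2-methylprop-2-en-1-ol
Product: 4 (Z)-(3-iodo-2-methylprop-2-enyloxy)triisopropylsilane
Conditions: TIPSCl, imidazole, DMF, 0 °C → rt
Reagents that add atoms: chlorotriisopropylsilane, CC(C)[Si](Cl)(C(C)C)C(C)C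
Why: Standard silylation of a primary alcohol; the bulky silyl ether resists O-to-C silyl migration in the vinyllithium of step 3, is inert to fluoride at 0 °C in step 13 and falls under the same mild acid as the aryl acetals in step 14.

Step 3
Reactants: 4 (Z)-(3-iodo-2-methylprop-2-enyloxy)triisopropylsilane
Product: 6 (Z)-3-methyl-4-(triisopropylsilyloxy)but-2-en-1-ol, via vinyllithium 5 (not isolated)
Conditions: t-BuLi (2.1 equiv), Et2O, −78 °C; (CH2O)n, −78 → 0 °C; H2O
Reagents that add atoms: formaldehyde (as paraformaldehyde), C=O
Why: Iodine–lithium exchange of an alkenyl iodide proceeds with retention of configuration and the vinyllithium adds to formaldehyde, a one-carbon homologation to the Z-allylic alcohol.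

Step 4
Reactants: 6 (Z)-3-methyl-4-(triisopropylsilyloxy)but-2-en-1-ol
Product: 7 (Z)-(4-bromo-2-methylbut-2-enyloxy)triisopropylsilane
Conditions: CBr4, PPh3, CH2Cl2, 0 °C
Reagents that add atoms: tetrabromomethane, BrC(Br)(Br)Br
Why: Appel bromination of a primary allylic alcohol under neutral conditions (SN2 at the alkoxyphosphonium) leaves the alkene geometry and the silyl ether untouched; the bromide is used at once.

Step 5
Reactants: 8 5-methoxyresorcinol
Product: 9 3-methoxy-5-(methoxymethoxy)phenol
Conditions: MOMCl (1.0 equiv), iPr2NEt, CH2Cl2, 0 °C → rt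
Reagents that add atoms: chloromethyl methyl ether, COCCl
Why: O-Alkylation of one of two equivalent phenols with one equivalent of reagent; the outcome is statistical, 9 is separated from bis-ether and unreacted 8 (recycled), which is acceptable as the first step on an inexpensive diol.

Step 6
Reactants: 9 3-methoxy-5-(methoxymethoxy)phenol
Product: 10 3-methoxy-5-(methoxymethoxy)phenyl N-isopropylcarbamate
Conditions: iPrNCO, Et3N (cat.), CH2Cl2, rt
Reagents that add atoms: isopropyl isocyanate, CC(C)N=C=O
Why: Base-catalysed addition of a phenol to an isocyanate; the N-monoalkyl carbamate is the strongest ortho-director available and can later be removed by base alone.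

Step 7
Reactants: 10 3-methoxy-5-(methoxymethoxy)phenyl N-isopropylcarbamate
Product: 14 5-methoxy-3-(methoxymethoxy)-2-(trimethylsilyl)phenyl N-isopropylcarbamate, via N-silyl carbamate 11 (not isolated), via ortho-lithiated carbamate 12 (not isolated), via N-silyl C-silyl carbamate 13 (not isolated)
Conditions: TMSOTf, TMEDA, Et2O, 0 °C → rt; n-BuLi (2.1 equiv), TMEDA, −78 °C; TMSCl, −78 °C → rt; aq. NaHCO3
Reagents that add atoms: chlorotrimethylsilane, C[Si](C)(C)Cl
Why: Directed ortho-metalation: after transient N-silylation the carbamate directs lithiation to C2, which is activated by both the carbamate and the acetal oxygen, in preference to C6 beside the weaker methoxy director; silylation of 12 and hydrolysis of the N–Si bond on the basic work-up give 14, which is purified at this stage.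

Step 8
Reactants: 14 5-methoxy-3-(methoxymethoxy)-2-(trimethylsilyl)phenyl N-isopropylcarbamate; 7 (Z)-(4-bromo-2-methylbut-2-enyloxy)triisopropylsilane
Product: 19 5-methoxy-3-(methoxymethoxy)-6-[(Z)-3-methyl-4-(triisopropylsilyloxy)but-2-enyl]-2-(trimethylsilyl)phenyl N-isopropylcarbamate, via N-triethylsilyl C-silyl carbamate 15 (not isolated), via aryllithium 16 (not isolated), via arylcopper 17 (not isolated), via N-triethylsilyl allylated carbamate 18 (not isolated)
Conditions: TESOTf, TMEDA, Et2O, 0 °C → rt; n-BuLi (2.1 equiv), TMEDA, −78 °C; CuBr·SMe2, THF, −78 °C; 7, −78 → −20 °C; aq. NH4Cl/NH3 (pH 8)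
Reagents that add atoms: none
Why: Second directed ortho-metalation at the only remaining position next to the carbamate, transmetalation to the arylcopper and SN2 substitution at the primary carbon of the allylic bromide, whose far alkene carbon is fully substituted. Nitrogen is masked here as the triethylsilyl derivative, which should outlast the warmer organocopper stage (loss of the mask would free the N-anion and expel the phenoxide) and still hydrolyse on the ammonia-buffered work-up. The low temperature prevents anionic carbamoyl migration and allyl equilibration, so the Z geometry is retained.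

Step 9
Reactants: 19 5-methoxy-3-(methoxymethoxy)-6-[(Z)-3-methyl-4-(triisopropylsilyloxy)but-2-enyl]-2-(trimethylsilyl)phenyl N-isopropylcarbamate
Product: 21 5-methoxy-3-(methoxymethoxy)-6-[(Z)-3-methyl-4-(triisopropylsilyloxy)but-2-enyl]-2-(trimethylsilyl)phenyl trifluoromethanesulfonate, via phenol 20 (not isolated)
Conditions: Et2NH, DBU, MeCN, 40 °C; PhNTf2, rt
Reagents that add atoms: N-phenylbis(trifluoromethanesulfonimide), O=S(=O)(N(c1ccccc1)S(=O)(=O)C(F)(F)F)C(F)(F)F
Why: E1cB cleavage of the N-monoalkyl carbamate (DBU removes N–H, the phenoxide leaves, the isocyanate is trapped by Et2NH as a urea) followed by O-sulfonylation of the phenoxide in the same flask; no acid touches the electron-rich arylsilane.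

Step 10
Reactants: 22 methyl 3,4-dihydroxybenzoate
Product: 23 methyl 3,4-bis(methoxymethoxy)benzoate
Conditions: MOMCl (2.5 equiv), iPr2NEt, CH2Cl2, 0 °C → rt
Reagents that add atoms: chloromethyl methyl ether, COCCl
Why: O-Alkylation of both phenols under amine base; the acetals tolerate every later basic step and leave under mild acid at the end.

Step 11
Reactants: 23 methyl 3,4-bis(methoxymethoxy)benzoate
Product: 24 3-[3,4-bis(methoxymethoxy)phenyl]-N-methoxy-N-methyl-3-oxopropanamide
Conditions: MeC(O)N(OMe)Me, LiN(iPr)2 (2.2 equiv each), THF, −78 → 0 °C; AcOH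
Reagents that add atoms: N-methoxy-N-methylacetamide, CC(=O)N(C)OC
Why: Crossed Claisen condensation: the lithium enolate of the acetamide is acylated by the methyl ester, and the second equivalent of enolate stores the product as its stabilised enolate, which stops further addition.

Step 12
Reactants: 24 3-[3,4-bis(methoxymethoxy)phenyl]-N-methoxy-N-methyl-3-oxopropanamide
Product: 25 (S)-3-hydroxy-N-methoxy-N-methyl-3-[3,4-bis(methoxymethoxy)phenyl]propanamide
Conditions: RuCl[(S,S)-TsDPEN](p-cymene) (1 mol%), HCO2Na, H2O/MeOH, 40 °C
Reagents that add atoms: none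
Why: Asymmetric transfer hydrogenation of an aryl ketone; with the (S,S)-ligand the aryl group lies beside the η6-arene (CH/π contact) and hydride goes to the face that gives the (S)-benzylic alcohol, as with aryl alkyl ketones and β-keto esters, while neutral aqueous formate spares the acetals.

Step 13
Reactants: 25 (S)-3-hydroxy-N-methoxy-N-methyl-3-[3,4-bis(methoxymethoxy)phenyl]propanamide; 21 5-methoxy-3-(methoxymethoxy)-6-[(Z)-3-methyl-4-(triisopropylsilyloxy)but-2-enyl]-2-(trimethylsilyl)phenyl trifluoromethanesulfonate
Product: 30 (2S)-2-[3,4-bis(methoxymethoxy)phenyl]-7-methoxy-5-(methoxymethoxy)-8-[(Z)-3-methyl-4-(triisopropylsilyloxy)but-2-enyl]chroman-4-one, via potassium alkoxide 26 (not isolated), via aryne 27 (not isolated), via aryl anion 28 (not isolated), via tetrahedral adduct 29 (not isolated)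
Conditions: KN(SiMe3)2 (1.0 equiv), THF, −78 °C; 21 (1.3 equiv), KF, 18-crown-6, THF, −78 → 0 °C; AcOH, −40 °C
Reagents that add atoms: none
Why: Proposed new method: fluoride attacks silicon of 21 and triflate leaves, giving aryne 27; alkoxide 26 adds to the aryne carbon that becomes C8a, and the resulting aryl anion 28, which has no O–H proton within reach because the hydroxyl was deprotonated beforehand, adds to the N-methoxy-N-methyl amide carbonyl to give the potassium-chelated tetrahedral adduct 29, which releases ketone 30 only on the cold acidic quench; the closest known reaction type is the fluoride-mediated annulation of arynes with salicylate esters to xanthones (O-arylation, then intramolecular acyl substitution), and new here are an aliphatic alkoxide as nucleophile and an N-methoxy-N-methyl amide as acceptor. Ring C is closed by a 6-exo-trig attack of C4a on the C4 carbonyl. No stereocentre is formed: C2 comes from 25 with retention because its C–O bond is never broken, and the transient C4 centre of 29 disappears on collapse. The regioselectivity needed (oxygen to C8a, carbon to C4a) is secured by the C5 acetal oxygen, whose σ-withdrawal distorts the aryne so that C8a is the more electrophilic terminus and the developing carbanion at C4a lies ortho to oxygen; this bias has to outweigh the steric shielding of C8a by the C8 chain. The chemoselectivity needed (acylation before proton transfer from C3–H or from HN(SiMe3)2) is secured by the six-membered intramolecular geometry and the absence of any O–H. Working at or below 0 °C keeps alkoxide 26 from retro-aldol cleavage, and because 29 persists until protonation no free base meets the flavanone.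

Step 14
Reactants: 30 (2S)-2-[3,4-bis(methoxymethoxy)phenyl]-7-methoxy-5-(methoxymethoxy)-8-[(Z)-3-methyl-4-(triisopropylsilyloxy)but-2-enyl]chroman-4-one
Product: 31 (2S)-2-(3,4-dihydroxyphenyl)-5-hydroxy-8-[(Z)-4-hydroxy-3-methylbut-2-enyl]-7-methoxychroman-4-one
Conditions: HCl (1.25 M in MeOH), 0 °C → rt
Reagents that add atoms: none
Why: Acid-catalysed transacetalisation of the three aryl acetals and methanolysis of the primary silyl ether in one operation; the C5 acetal is activated by the neighbouring carbonyl, the C8 chain has no ortho phenol to cyclise onto, and room temperature should keep C2 and the allylic alcohol intact.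

## Compound list

1 | propargyl alcohol (prop-2-yn-1-ol) | C#CCO | starting material
2 | (Z)-[3-(bromomagnesiooxy)-2-methylprop-1-enyl]magnesium bromide | Br[Mg]/C=C(/C)CO[Mg]Br | intermediate
3 | (Z)-3-iodo-2-methylprop-2-en-1-ol | I/C=C(/C)CO | intermediate
4 | (Z)-(3-iodo-2-methylprop-2-enyloxy)triisopropylsilane | I/C=C(/C)CO[Si](C(C)C)(C(C)C)C(C)C | intermediate
5 | (Z)-[2-methyl-3-(triisopropylsilyloxy)prop-1-enyl]lithium | [Li]/C=C(/C)CO[Si](C(C)C)(C(C)C)C(C)C | intermediate
6 | (Z)-3-methyl-4-(triisopropylsilyloxy)but-2-en-1-ol | OC/C=C(/C)CO[Si](C(C)C)(C(C)C)C(C)C | intermediate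
7 | (Z)-(4-bromo-2-methylbut-2-enyloxy)triisopropylsilane | BrC/C=C(/C)CO[Si](C(C)C)(C(C)C)C(C)C | intermediate
8 | 5-methoxyresorcinol | COc1cc(O)cc(O)c1 | starting material
9 | 3-methoxy-5-(methoxymethoxy)phenol | COCOc1cc(O)cc(OC)c1 | intermediate
10 | 3-methoxy-5-(methoxymethoxy)phenyl N-isopropylcarbamate | CC(C)NC(=O)Oc1cc(OC)cc(OCOC)c1 | intermediate
11 | 3-methoxy-5-(methoxymethoxy)phenyl N-isopropyl-N-(trimethylsilyl)carbamate | CC(C)N([Si](C)(C)C)C(=O)Oc1cc(OC)cc(OCOC)c1 | intermediate
12 | {2-[N-isopropyl-N-(trimethylsilyl)carbamoyloxy]-4-methoxy-6-(methoxymethoxy)phenyl}lithium | CC(C)N([Si](C)(C)C)C(=O)Oc1cc(OC)cc(OCOC)c1[Li] | intermediate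
13 | 5-methoxy-3-(methoxymethoxy)-2-(trimethylsilyl)phenyl N-isopropyl-N-(trimethylsilyl)carbamate | CC(C)N([Si](C)(C)C)C(=O)Oc1cc(OC)cc(OCOC)c1[Si](C)(C)C | intermediate
14 | 5-methoxy-3-(methoxymethoxy)-2-(trimethylsilyl)phenyl N-isopropylcarbamate | CC(C)NC(=O)Oc1cc(OC)cc(OCOC)c1[Si](C)(C)C | intermediate
15 | 5-methoxy-3-(methoxymethoxy)-2-(trimethylsilyl)phenyl N-isopropyl-N-(triethylsilyl)carbamate | CC(C)N([Si](CC)(CC)CC)C(=O)Oc1cc(OC)cc(OCOC)c1[Si](C)(C)C | intermediate
16 | {2-[N-isopropyl-N-(triethylsilyl)carbamoyloxy]-6-methoxy-4-(methoxymethoxy)-3-(trimethylsilyl)phenyl}lithium | CC(C)N([Si](CC)(CC)CC)C(=O)Oc1c([Li])c(OC)cc(OCOC)c1[Si](C)(C)C | intermediate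
17 | {2-[N-isopropyl-N-(triethylsilyl)carbamoyloxy]-6-methoxy-4-(methoxymethoxy)-3-(trimethylsilyl)phenyl}copper | CC(C)N([Si](CC)(CC)CC)C(=O)Oc1c([Cu])c(OC)cc(OCOC)c1[Si](C)(C)C | intermediate
18 | 5-methoxy-3-(methoxymethoxy)-6-[(Z)-3-methyl-4-(triisopropylsilyloxy)but-2-enyl]-2-(trimethylsilyl)phenyl N-isopropyl-N-(triethylsilyl)carbamate | CC(C)N([Si](CC)(CC)CC)C(=O)Oc1c(C/C=C(/C)CO[Si](C(C)C)(C(C)C)C(C)C)c(OC)cc(OCOC)c1[Si](C)(C)C | intermediate
19 | 5-methoxy-3-(methoxymethoxy)-6-[(Z)-3-methyl-4-(triisopropylsilyloxy)but-2-enyl]-2-(trimethylsilyl)phenyl N-isopropylcarbamate | CC(C)NC(=O)Oc1c(C/C=C(/C)CO[Si](C(C)C)(C(C)C)C(C)C)c(OC)cc(OCOC)c1[Si](C)(C)C | intermediate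
20 | 5-methoxy-3-(methoxymethoxy)-6-[(Z)-3-methyl-4-(triisopropylsilyloxy)but-2-enyl]-2-(trimethylsilyl)phenol | Oc1c(C/C=C(/C)CO[Si](C(C)C)(C(C)C)C(C)C)c(OC)cc(OCOC)c1[Si](C)(C)C | intermediate
21 | 5-methoxy-3-(methoxymethoxy)-6-[(Z)-3-methyl-4-(triisopropylsilyloxy)but-2-enyl]-2-(trimethylsilyl)phenyl trifluoromethanesulfonate | C[Si](C)(C)c1c(OCOC)cc(OC)c(C/C=C(/C)CO[Si](C(C)C)(C(C)C)C(C)C)c1OS(=O)(=O)C(F)(F)F | intermediate
22 | methyl 3,4-dihydroxybenzoate | COC(=O)c1ccc(O)c(O)c1 | starting material
23 | methyl 3,4-bis(methoxymethoxy)benzoate | COC(=O)c1ccc(OCOC)c(OCOC)c1 | intermediate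
24 | 3-[3,4-bis(methoxymethoxy)phenyl]-N-methoxy-N-methyl-3-oxopropanamide | COCOc1ccc(C(=O)CC(=O)N(C)OC)cc1OCOC | intermediate
25 | (S)-3-hydroxy-N-methoxy-N-methyl-3-[3,4-bis(methoxymethoxy)phenyl]propanamide | O[C@H](c1ccc(OCOC)c(OCOC)c1)CC(=O)N(C)OC | intermediate
26 | potassium (S)-1-[3,4-bis(methoxymethoxy)phenyl]-3-[methoxy(methyl)amino]-3-oxopropan-1-olate | [K+].[O-][C@H](c1ccc(OCOC)c(OCOC)c1)CC(=O)N(C)OC | intermediate
27 | 5-methoxy-3-(methoxymethoxy)-6-[(Z)-3-methyl-4-(triisopropylsilyloxy)but-2-enyl]benzyne (1,2-didehydrobenzene) | COC1=C(C/C=C(/C)CO[Si](C(C)C)(C(C)C)C(C)C)C#CC(OCOC)=C1 | intermediate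
28 | {2-[(S)-1-[3,4-bis(methoxymethoxy)phenyl]-3-[methoxy(methyl)amino]-3-oxopropoxy]-4-methoxy-6-(methoxymethoxy)-3-[(Z)-3-methyl-4-(triisopropylsilyloxy)but-2-enyl]phenyl}potassium | [K+].COc1cc(OCOC)[c-]c(O[C@H](c2ccc(OCOC)c(OCOC)c2)CC(=O)N(C)OC)c1C/C=C(/C)CO[Si](C(C)C)(C(C)C)C(C)C | intermediate
29 | potassium (2S)-2-[3,4-bis(methoxymethoxy)phenyl]-7-methoxy-4-[methoxy(methyl)amino]-5-(methoxymethoxy)-8-[(Z)-3-methyl-4-(triisopropylsilyloxy)but-2-enyl]chroman-4-olate (either configuration at C4) | [K+].COc1cc(OCOC)c2c(c1C/C=C(/C)CO[Si](C(C)C)(C(C)C)C(C)C)O[C@H](c1ccc(OCOC)c(OCOC)c1)CC2([O-])N(C)OC | intermediate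
30 | (2S)-2-[3,4-bis(methoxymethoxy)phenyl]-7-methoxy-5-(methoxymethoxy)-8-[(Z)-3-methyl-4-(triisopropylsilyloxy)but-2-enyl]chroman-4-one | COc1cc(OCOC)c2c(c1C/C=C(/C)CO[Si](C(C)C)(C(C)C)C(C)C)O[C@H](c1ccc(OCOC)c(OCOC)c1)CC2=O | intermediate
31 | (2S)-2-(3,4-dihydroxyphenyl)-5-hydroxy-8-[(Z)-4-hydroxy-3-methylbut-2-enyl]-7-methoxychroman-4-one | COc1cc(O)c2c(c1C/C=C(/C)CO)O[C@H](c1ccc(O)c(O)c1)CC2=O | target

## Step count and risks

Total step count: 14 (steps 1–4 side chain, 5–9 ring A fragment, 10–12 carbinol fragment, 13 annulation, 14 deprotection). Longest linear sequence: 8 steps (1, 2, 3, 4, 8, 9, 13, 14).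

Least certain steps:

Step 13 (key step, new chemistry). What may go wrong:
- proton transfer to the aryl anion from C3–H or from HN(SiMe3)2 outrunning acylation, which stops the sequence at the uncyclised ether and opens the way to β-elimination of the aryloxide;
- loss of regiocontrol in the alkoxide addition, because the C8 chain shields C8a sterically while the C5 oxygen directs there electronically;
- retro-aldol fragmentation of the alkoxide before it meets the aryne;
- early collapse of the tetrahedral adduct, releasing a basic amide that opens ring C and racemises C2;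
- attack of the alkoxide at silicon or at sulfur of the triflate, which consumes the nucleophile before the aryne is formed.

The fallback uses known reactions only and changes the order of bond formation (O1–C2 by Mitsunobu displacement with inversion, C4–C4a by Parham cyclisation). It sets out from 19 and 24 and returns to the route at 30. Ipso-bromodesilylation of 19 with NBS in MeCN at 0 °C should give 2-bromo-5-methoxy-3-(methoxymethoxy)-6-[(Z)-3-methyl-4-(triisopropylsilyloxy)but-2-enyl]phenyl N-isopropylcarbamate F1. Et2NH/DBU as in step 9, without the triflating agent, should give 2-bromo-5-methoxy-3-(methoxymethoxy)-6-[(Z)-3-methyl-4-(triisopropylsilyloxy)but-2-enyl]phenol F2. Ketone 24 is reduced as in step 12 but with RuCl[(R,R)-TsDPEN](p-cymene) to (R)-3-hydroxy-N-methoxy-N-methyl-3-[3,4-bis(methoxymethoxy)phenyl]propanamide F3. Mitsunobu etherification of F2 with F3 (PPh3, DIAD, toluene, 0 °C) inverts the carbinol and gives (S)-3-{2-bromo-5-methoxy-3-(methoxymethoxy)-6-[(Z)-3-methyl-4-(triisopropylsilyloxy)but-2-enyl]phenoxy}-N-methoxy-N-methyl-3-[3,4-bis(methoxymethoxy)phenyl]propanamide F4. Bromine–lithium exchange with t-BuLi in THF at −78 °C is then followed by cyclisation of the aryllithium onto the N-methoxy-N-methyl amide and, after an acidic quench, gives 30.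

Step 8. What may go wrong:
- lithiation at C4 instead of C6, or incomplete lithiation;
- anionic migration of the carbamoyl group to carbon before transmetalation;
- substitution at the far end of the allyl unit, giving the branched skeleton;
- E/Z drift through equilibration of the allylcopper species;
- self-destruction of the Z-configured allylic bromide;
- slow hydrolysis of the N–Si bond on work-up, leaving N-silylated material that step 9 cannot cleave.

The fallback replaces aryl–allyl substitution by a benzyl–alkenyl cross-coupling. It sets out from 14 and 4 and returns at 19, and it also makes steps 3 and 4 unnecessary. Aryllithium 16, generated as in step 8, is quenched with MeI to give after work-up 5-methoxy-3-(methoxymethoxy)-6-methyl-2-(trimethylsilyl)phenyl N-isopropylcarbamate F5. After renewed N-silylation with TESOTf and TMEDA, lateral lithiation of the methyl group with LiN(iPr)2 at −78 °C and transmetalation with ZnCl2 give {2-[N-isopropyl-N-(triethylsilyl)carbamoyloxy]-6-methoxy-4-(methoxymethoxy)-3-(trimethylsilyl)benzyl}zinc chloride F6. This is coupled with alkenyl iodide 4 under Pd(PPh3)4 catalysis (Negishi coupling, retention at the alkenyl carbon) to 18 and hence, on work-up, 19.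

Step 7. What may go wrong:
- partition of the lithiation between C2 (beside the acetal oxygen) and C6 (beside the methoxy group), since both are ortho to the carbamate;
- protodesilylation of the very electron-rich arylsilane if the work-up turns acidic.

The fallback removes the regiochemical question by symmetry and the statistical step 5 with it. It sets out from 8 and returns at 14. Compound 8 with two equivalents of iPrNCO gives 5-methoxy-1,3-phenylene bis(N-isopropylcarbamate) F7. Double N-silylation, lithiation at the carbon between the two carbamates and TMSCl give 5-methoxy-2-(trimethylsilyl)-1,3-phenylene bis(N-isopropylcarbamate) F8. Et2NH/DBU removes one carbamate, the second being slower because it would have to expel a dianion, to give 3-hydroxy-5-methoxy-2-(trimethylsilyl)phenyl N-isopropylcarbamate F9. MOMCl/iPr2NEt then gives 14.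

Step 14. What may go wrong:
- acid-promoted opening and reclosure of ring C at C2, eroding the enantiomeric purity;
- ionisation of the liberated allylic alcohol with solvolysis or transposition;
- incomplete cleavage of the catechol acetals at the low temperature chosen to avoid the first two.

The fallback is a staged, orthogonal deprotection without Brønsted acid. It sets out from 30 and returns at 31. HF·pyridine buffered with pyridine in THF at 0 °C removes only the silyl ether and gives (2S)-2-[3,4-bis(methoxymethoxy)phenyl]-8-[(Z)-4-hydroxy-3-methylbut-2-enyl]-7-methoxy-5-(methoxymethoxy)chroman-4-one F10. The three aryl acetals are then exchanged with TMSOTf and 2,2′-bipyridyl in MeCN at 0 °C and the resulting silyl ethers are hydrolysed by water on work-up to give 31.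

## Further compounds

F1 | step 13 | 2-bromo-5-methoxy-3-(methoxymethoxy)-6-[(Z)-3-methyl-4-(triisopropylsilyloxy)but-2-enyl]phenyl N-isopropylcarbamate | CC(C)NC(=O)Oc1c(C/C=C(/C)CO[Si](C(C)C)(C(C)C)C(C)C)c(OC)cc(OCOC)c1Br
F2 | step 13 | 2-bromo-5-methoxy-3-(methoxymethoxy)-6-[(Z)-3-methyl-4-(triisopropylsilyloxy)but-2-enyl]phenol | Oc1c(C/C=C(/C)CO[Si](C(C)C)(C(C)C)C(C)C)c(OC)cc(OCOC)c1Br
F3 | step 13 | (R)-3-hydroxy-N-methoxy-N-methyl-3-[3,4-bis(methoxymethoxy)phenyl]propanamide | O[C@@H](c1ccc(OCOC)c(OCOC)c1)CC(=O)N(C)OC
F4 | step 13 | (S)-3-{2-bromo-5-methoxy-3-(methoxymethoxy)-6-[(Z)-3-methyl-4-(triisopropylsilyloxy)but-2-enyl]phenoxy}-N-methoxy-N-methyl-3-[3,4-bis(methoxymethoxy)phenyl]propanamide | COCOc1cc(OC)c(C/C=C(/C)CO[Si](C(C)C)(C(C)C)C(C)C)c(O[C@H](c2ccc(OCOC)c(OCOC)c2)CC(=O)N(C)OC)c1Br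
F5 | step 8 | 5-methoxy-3-(methoxymethoxy)-6-methyl-2-(trimethylsilyl)phenyl N-isopropylcarbamate | CC(C)NC(=O)Oc1c(C)c(OC)cc(OCOC)c1[Si](C)(C)C
F6 | step 8 | {2-[N-isopropyl-N-(triethylsilyl)carbamoyloxy]-6-methoxy-4-(methoxymethoxy)-3-(trimethylsilyl)benzyl}zinc chloride | CC(C)N([Si](CC)(CC)CC)C(=O)Oc1c(C[Zn]Cl)c(OC)cc(OCOC)c1[Si](C)(C)C
F7 | step 7 | 5-methoxy-1,3-phenylene bis(N-isopropylcarbamate) | CC(C)NC(=O)Oc1cc(OC)cc(OC(=O)NC(C)C)c1
F8 | step 7 | 5-methoxy-2-(trimethylsilyl)-1,3-phenylene bis(N-isopropylcarbamate) | CC(C)NC(=O)Oc1cc(OC)cc(OC(=O)NC(C)C)c1[Si](C)(C)C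
F9 | step 7 | 3-hydroxy-5-methoxy-2-(trimethylsilyl)phenyl N-isopropylcarbamate | CC(C)NC(=O)Oc1cc(OC)cc(O)c1[Si](C)(C)C
F10 | step 14 | (2S)-2-[3,4-bis(methoxymethoxy)phenyl]-8-[(Z)-4-hydroxy-3-methylbut-2-enyl]-7-methoxy-5-(methoxymethoxy)chroman-4-one | COc1cc(OCOC)c2c(c1C/C=C(/C)CO)O[C@H](c1ccc(OCOC)c(OCOC)c1)CC2=O
A1 | alternative 1 | (2S)-8-allyl-2-(2,2-diphenyl-1,3-benzodioxol-5-yl)-5-hydroxy-4-oxochroman-7-yl methacrylate | C=CCc1c(OC(=O)C(C)=C)cc(O)c2c1O[C@H](c1ccc3OC(c4ccccc4)(c4ccccc4)Oc3c1)CC2=O
A2 | alternative 1 | (2S)-flavanone with a seven-membered 3-methyl unsaturated lactone bridging O7 and C8, ring B as diphenylmethylene ketal | CC1=CCc2c(OC1=O)cc(O)c1c2O[C@H](c2ccc3OC(c4ccccc4)(c4ccccc4)Oc3c2)CC1=O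
A3 | alternative 2 | (S)-5-[3,4-bis(methoxymethoxy)phenyl]-1-tert-butoxy-5-{[(Z)-6-(tert-butyldimethylsilyloxy)-5-methylhex-4-en-1-ynyl]oxy}pent-1-yn-3-one | CC(C)(C)[Si](C)(C)OC/C(C)=C\CC#CO[C@H](c1ccc(OCOC)c(OCOC)c1)CC(=O)C#COC(C)(C)C
A4 | alternative 2 | methoxyacetylene | COC#C
A5 | alternative 2 | (2S)-2-[3,4-bis(methoxymethoxy)phenyl]-5-tert-butoxy-7-methoxy-8-[(Z)-4-(tert-butyldimethylsilyloxy)-3-methylbut-2-enyl]chroman-4-one | COc1cc(OC(C)(C)C)c2c(c1C/C=C(/C)CO[Si](C)(C)C(C)(C)C)O[C@H](c1ccc(OCOC)c(OCOC)c1)CC2=O
A6 | alternative 3 | 2-diazo-1-{2-[3,4-bis(tert-butyldimethylsilyloxy)benzyloxy]-6-(tert-butyldimethylsilyloxy)-4-methoxy-3-[(Z)-4-(tert-butyldimethylsilyloxy)-3-methylbut-2-enyl]phenyl}ethanone | COc1cc(O[Si](C)(C)C(C)(C)C)c(C(=O)C=[N+]=[N-])c(OCc2ccc(O[Si](C)(C)C(C)(C)C)c(O[Si](C)(C)C(C)(C)C)c2)c1C/C=C(/C)CO[Si](C)(C)C(C)(C)C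
A7 | alternative 3 | (2S)-2-[3,4-bis(tert-butyldimethylsilyloxy)phenyl]-5-(tert-butyldimethylsilyloxy)-7-methoxy-8-[(Z)-4-(tert-butyldimethylsilyloxy)-3-methylbut-2-enyl]chroman-4-one | COc1cc(O[Si](C)(C)C(C)(C)C)c2c(c1C/C=C(/C)CO[Si](C)(C)C(C)(C)C)O[C@H](c1ccc(O[Si](C)(C)C(C)(C)C)c(O[Si](C)(C)C(C)(C)C)c1)CC2=O
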